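**Retrosynthetic overview**
- Last operation: a resorcinol triol, triethyl orthoformate and a 4-hydroxy-2-pyrone are joined in one flask. The orthoformate carbon becomes C4, the pyrone is opened as the acyl donor, and the coumarin lactone and the dihydropyranone both close.
- Pyrone (carries the dihydropyranone stereocentre): ethyl (S)-3-hydroxybutanoate + ethyl acetoacetate dianion, then lactonisation.
- Resorcinol triol: hydrogenolysis (O-benzyl and benzylic C–O) of a cis-3,4-dimethylisochroman made by oxa-Pictet–Spengler reaction with formaldehyde; the tether delivers the ring methyl.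
- Side chain: aryl Grignard opening of (2R,3R)-2,3-epoxybutane sets both stereocentres.
- Ring order: temporary isochroman (closed in step 2, reopened in step 3), pyrone (closed in step 5, reopened in step 6), then coumarin and dihydropyranone together in step 6.

Assumption: the target is read as (2R,3R) in the 3-hydroxybutan-2-yl chain and (S) at the dihydropyranone methyl carbon, and 1 and 2 are treated as catalogue compounds.

**Step 1**
Reactants: 1 1,3-bis(benzyloxy)-5-bromobenzene; 2 (2R,3R)-2,3-dimethyloxirane
Product: 4 (2R,3R)-3-[3,5-bis(benzyloxy)phenyl]butan-2-ol, via aryl Grignard 3 (not isolated)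
Conditions: Mg, THF, 50 °C; then CuI (10 mol%), 2, −30 → 0 °C; 1 M HCl quench
Reagents that add atoms: none
Why: Cu-catalysed SN2 opening of the C2-symmetric trans-epoxide by the aryl Grignard reagent (both epoxide carbons are equivalent) inverts the attacked carbon and retains the carbinol carbon, which sets both side-chain stereocentres as (2R,3R) in one step.

**Step 2**
Reactants: 4 (2R,3R)-3-[3,5-bis(benzyloxy)phenyl]butan-2-ol
Product: 5 (3R,4R)-6,8-bis(benzyloxy)-3,4-dimethyl-3,4-dihydro-1H-isochromene
Conditions: (CH2O)n, TsOH·H2O (10 mol%), CH2Cl2, 40 °C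
Reagents that add atoms: paraformaldehyde (reacts as formaldehyde), C=O
Why: In this oxa-Pictet–Spengler reaction the oxocarbenium ion from the secondary alcohol and formaldehyde can only close a six-membered ring onto the arene carbon ortho to the tether (para to a benzyloxy group), so the future ring-methyl carbon is placed regiospecifically and no stereocentre is touched.

**Step 3**
Reactants: 5 (3R,4R)-6,8-bis(benzyloxy)-3,4-dimethyl-3,4-dihydro-1H-isochromene
Product: 6 5-[(2R,3R)-3-hydroxybutan-2-yl]-4-methylbenzene-1,3-diol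
Conditions: H2 (5 bar), Pd(OH)2/C, EtOH–AcOH, HCl (cat.), 50 °C
Reagents that add atoms: none
Why: Catalytic hydrogenolysis removes both O-benzyl groups and then cleaves the benzylic C1–O bond of the isochroman, which the ortho and para hydroxyls activate through a quinone-methide-like cation under acid, leaving the ring methyl and the free side-chain alcohol with both stereocentres intact.

**Step 4**
Reactants: 7 ethyl acetoacetate; 8 ethyl (3S)-3-hydroxybutanoate
Product: 10 ethyl (7S)-7-hydroxy-3,5-dioxooctanoate, via dilithio dianion 9 (not isolated)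
Conditions: 7 + LDA (2.05 equiv), THF, 0 °C; 8 (0.3 equiv), −20 → 0 °C; 1 M HCl, 0 °C
Reagents that add atoms: none
Why: Huckin–Weiler γ-acylation (crossed Claisen condensation) of the acetoacetate dianion with the lithium alkoxide of the β-hydroxy ester, run with excess dianion as in Claisen condensations of unprotected β-hydroxy esters with ester enolates, builds the triketide chain while the (S)-carbinol carbon is a spectator.

**Step 5**
Reactants: 10 ethyl (7S)-7-hydroxy-3,5-dioxooctanoate
Product: 11 4-hydroxy-6-[(2S)-2-hydroxypropyl]-2H-pyran-2-one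
Conditions: DBU (1.5 equiv), toluene, 80 °C; 1 M HCl
Reagents that add atoms: none
Why: DBU-mediated lactonisation of a 3,5-dioxo ester (C5 enolate oxygen onto the ester) is the standard 4-hydroxy-2-pyrone synthesis; it leaves C3 as the only nucleophilic carbon and breaks no bond to the stereocentre.

**Step 6**
Reactants: 6 5-[(2R,3R)-3-hydroxybutan-2-yl]-4-methylbenzene-1,3-diol; 11 4-hydroxy-6-[(2S)-2-hydroxypropyl]-2H-pyran-2-one
Product: 14 7-hydroxy-5-[(2R,3R)-3-hydroxybutan-2-yl]-6-methyl-3-[(2S)-2-methyl-4-oxo-3,4-dihydro-2H-pyran-6-yl]-2H-chromen-2-one (CNP0270207.1), via cyclic ethoxy acetal 12 (not isolated), via diketo coumarin 13 (not isolated)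
Conditions: HC(OEt)3 (3 equiv), TFA (10 mol%), CH2Cl2, 25 °C, evaporate; 11 (1.0 equiv), piperidine/AcOH (30 mol%), EtOH, 50 °C; then TsOH·H2O (0.5 equiv), 60 °C
Reagents that add atoms: triethyl orthoformate, CCOC(OCC)OCC
Why: Proposed new method: tether-directed orthoformate formylation (oxa-Pictet–Spengler type, the way isochromene rings are closed onto resorcinols) gives acetal 12 at the only free position ortho to the side chain, its quinone-methide form is attacked by C3 of pyrone 11 (Knoevenagel type), retro-oxa-Michael opening and attack of the ortho phenol on the pyrone lactone carbonyl (the known salicylaldehyde + 4-hydroxy-6-methyl-2-pyrone to 3-acetoacetylcoumarin ring transformation) give 13, and acid-catalysed hemiketalisation–dehydration of the δ-hydroxy-β-diketone closes the dihydropyranone, all without breaking a bond at any of the three stereocentres.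

**Compound list**
1 | 1,3-bis(benzyloxy)-5-bromobenzene | Brc1cc(OCc2ccccc2)cc(OCc2ccccc2)c1 | starting material
2 | (2R,3R)-2,3-dimethyloxirane (trans-2,3-epoxybutane) | C[C@H]1O[C@@H]1C | starting material
3 | [3,5-bis(benzyloxy)phenyl]magnesium bromide (not isolated) | Br[Mg]c1cc(OCc2ccccc2)cc(OCc2ccccc2)c1 | intermediate
4 | (2R,3R)-3-[3,5-bis(benzyloxy)phenyl]butan-2-ol | C[C@@H](O)[C@H](C)c1cc(OCc2ccccc2)cc(OCc2ccccc2)c1 | intermediate
5 | (3R,4R)-6,8-bis(benzyloxy)-3,4-dimethyl-3,4-dihydro-1H-isochromene (cis-dimethyl isochroman) | C[C@H]1OCc2c(OCc3ccccc3)cc(OCc3ccccc3)cc2[C@H]1C | intermediate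
6 | 5-[(2R,3R)-3-hydroxybutan-2-yl]-4-methylbenzene-1,3-diol | Cc1c(O)cc(O)cc1[C@@H](C)[C@@H](C)O | intermediate
7 | ethyl acetoacetate | CCOC(=O)CC(C)=O | starting material
8 | ethyl (3S)-3-hydroxybutanoate | CCOC(=O)C[C@H](C)O | starting material
9 | dilithio dianion of ethyl acetoacetate (not isolated) | [Li]OC(=C)C=C(O[Li])OCC | intermediate
10 | ethyl (7S)-7-hydroxy-3,5-dioxooctanoate | CCOC(=O)CC(=O)CC(=O)C[C@H](C)O | intermediate
11 | 4-hydroxy-6-[(2S)-2-hydroxypropyl]-2H-pyran-2-one | O=c1cc(O)cc(C[C@H](C)O)o1 | intermediate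
12 | (3R,4R)-1-ethoxy-3,4,5-trimethyl-3,4-dihydro-1H-isochromene-6,8-diol, both C1 epimers (not isolated) | Cc1c(O)cc(O)c2c1[C@@H](C)[C@@H](C)OC2OCC | intermediate
13 | 7-hydroxy-5-[(2R,3R)-3-hydroxybutan-2-yl]-3-[(5S)-5-hydroxy-3-oxohexanoyl]-6-methyl-2H-chromen-2-one (not isolated) | Cc1c(O)cc2oc(=O)c(C(=O)CC(=O)C[C@H](C)O)cc2c1[C@@H](C)[C@@H](C)O | intermediate
14 | 7-hydroxy-5-[(2R,3R)-3-hydroxybutan-2-yl]-6-methyl-3-[(2S)-2-methyl-4-oxo-3,4-dihydro-2H-pyran-6-yl]-2H-chromen-2-one (CNP0270207.1) | Cc1c(O)cc2oc(=O)c(C3=CC(=O)C[C@H](C)O3)cc2c1[C@@H](C)[C@@H](C)O | target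

**Count**
Total steps: 6. Longest linear sequence: 4 (steps 1, 2, 3, 6); the pyrone arm is 3 (steps 4, 5, 6).

**Three steps most likely to fail**

Step 6 is the riskiest. The quinone-methide form of acetal 12 can be trapped by a second arene instead of the pyrone. A second pyrone can add to the arylidene intermediate before translactonisation. The β-hydroxy ketone in 13 can undergo retro-aldol cleavage under the amine. The fallback makes the rings one at a time, sets out from 6 and 10 and comes back at 14. Compound 6 alone is treated with HC(OEt)3/TFA and the acetal is hydrolysed with aqueous acid to 2,4-dihydroxy-6-[(2R,3R)-3-hydroxybutan-2-yl]-5-methylbenzaldehyde F1 (in equilibrium with its lactol). Ester 10 is cyclodehydrated with TsOH to ethyl 2-[(2S)-2-methyl-4-oxo-3,4-dihydro-2H-pyran-6-yl]acetate F2, so the dihydropyranone is already closed. A classical Knoevenagel condensation–lactonisation of F1 with F2 (piperidine/AcOH, EtOH) then gives 14.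

Step 3 may stop at the debenzylated isochroman, because cyclic benzyl ethers are cleaved more slowly than open ones. The fallback installs the methyl group by cross-coupling instead of by the C1 tether, sets out from 4 and comes back at 6. NBS in MeCN brominates 4 para to a benzyloxy group and ortho to the chain, giving (2R,3R)-3-[3,5-bis(benzyloxy)-2-bromophenyl]butan-2-ol F3. Suzuki methylation (trimethylboroxine, Pd(dppf)Cl2, K2CO3, dioxane, 90 °C) gives (2R,3R)-3-[3,5-bis(benzyloxy)-2-methylphenyl]butan-2-ol F4. Plain O-debenzylation (H2, Pd/C, EtOH) then gives 6.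

Step 4 may give low conversion, because the dianion must acylate an ester that carries a neighbouring alkoxide and the product quenches further dianion. The fallback uses a Weinreb amide and a dioxinone nucleophile and forms the pyrone thermally without base; it sets out from 8 and comes back at 11. Compound 8 is converted with MeNHOMe·HCl/i-PrMgCl into (3S)-3-hydroxy-N-methoxy-N-methylbutanamide F5. Excess lithium dienolate of the bought reagent 2,2,6-trimethyl-4H-1,3-dioxin-4-one (LiHMDS, THF, −78 °C) acylates F5 at the γ-carbon to give 6-[(4S)-4-hydroxy-2-oxopentyl]-2,2-dimethyl-4H-1,3-dioxin-4-one F6. Heating F6 in toluene at 110 °C releases the acylketene, which closes onto the remote enol to give 11.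

**Further compounds**
F1 | step 6 | 2,4-dihydroxy-6-[(2R,3R)-3-hydroxybutan-2-yl]-5-methylbenzaldehyde | Cc1c(O)cc(O)c(C=O)c1[C@@H](C)[C@@H](C)O
F2 | step 6 | ethyl 2-[(2S)-2-methyl-4-oxo-3,4-dihydro-2H-pyran-6-yl]acetate | CCOC(=O)CC1=CC(=O)C[C@H](C)O1
F3 | step 3 | (2R,3R)-3-[3,5-bis(benzyloxy)-2-bromophenyl]butan-2-ol | C[C@@H](O)[C@H](C)c1cc(OCc2ccccc2)cc(OCc2ccccc2)c1Br
F4 | step 3 | (2R,3R)-3-[3,5-bis(benzyloxy)-2-methylphenyl]butan-2-ol | C[C@@H](O)[C@H](C)c1cc(OCc2ccccc2)cc(OCc2ccccc2)c1C
F5 | step 4 | (3S)-3-hydroxy-N-methoxy-N-methylbutanamide | CON(C)C(=O)C[C@H](C)O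
F6 | step 4 | 6-[(4S)-4-hydroxy-2-oxopentyl]-2,2-dimethyl-4H-1,3-dioxin-4-one | CC1(C)OC(=O)C=C(CC(=O)C[C@H](C)O)O1
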